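## Retrosynthetic overview

1. No carbocycle is built: the cyclopentenone is bought as (R)-silyloxy enone 1, whose carbinol carbon (future C9) is the only purchased stereocentre. The only ring formed is a transient oxirane (line 4).
2. C7=C8: aldol condensation at C8 while the carbonyl is still on C12. The usual E alkylidene (chain anti to C=O) becomes the 7Z geometry once the carbonyl is moved to C9.
3. C12–C13 (key bond, only stereocentre): a cathodically generated (Z)-oct-2-enylbarium adds 1,2 to the C12 ketone, anti to the silyloxy group.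
4. Endgame: desilylation and oxidation at C9 (carbonyl transposition), then C10–Cl by 10,11-epoxidation and opening with HCl.
5. Chains: a (Z)-enal and a (Z)-allylic chloride, each made in one or two steps from a commercial alcohol.

Assumption: C1–C20 are prostanoid atom numbers of the target; the starting materials of steps 1, 3 and 4 are taken as purchasable; the transient epoxide is drawn cis to the 12-hydroxyl (the other isomer would converge in the last step).

## Route

Step 1
Reactants: 2 methyl 7-hydroxyhept-5-ynoate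
Product: 3 methyl (5Z)-7-hydroxyhept-5-enoate
Conditions: H2 (1 atm), Pd/CaCO3 poisoned with Pb(OAc)2, quinoline, EtOAc, 0 °C
Reagents that add atoms: none
Why: Lindlar semi-hydrogenation delivers H2 syn to the alkyne on the poisoned palladium surface and stops at the 5Z alkene; ester and alcohol are inert.

Step 2
Reactants: 3 methyl (5Z)-7-hydroxyhept-5-enoate
Product: 4 methyl (5Z)-7-oxohept-5-enoate
Conditions: Dess–Martin periodinane, pyridine, CH2Cl2, 0 °C
Reagents that add atoms: none
Why: Dess–Martin oxidation of a primary allylic alcohol under buffered, non-basic conditions keeps the Z enal from isomerising.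

Step 3
Reactants: 1 (4R)-4-[(tert-butyldimethylsilyl)oxy]cyclopent-2-en-1-one; 4 methyl (5Z)-7-oxohept-5-enoate
Product: 7 methyl (5Z,7E)-7-[(5S)-5-[(tert-butyldimethylsilyl)oxy]-2-oxocyclopent-3-en-1-ylidene]hept-5-enoate, via lithium aldolate 5 (not isolated), via aldol mesylate 6 (not isolated)
Conditions: LiN(iPr)2, THF, −78 °C; 4; then MsCl, Et3N, −78 → 0 °C
Reagents that add atoms: none
Why: Aldol condensation: kinetic deprotonation of 1 at the α′ CH2 (future C8) and addition to 4 give 5, mesylation gives 6, and E1cB elimination gives the alkylidene ketone with the chain anti to the carbonyl (E); loss of the silyloxy group from the enolates is blocked because it would create a cyclopentadienone, and C9 is untouched.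

Step 4
Reactants: 8 (2Z)-oct-2-en-1-ol
Product: 9 (2Z)-1-chlorooct-2-ene
Conditions: PPh3, CCl4, 60 °C
Reagents that add atoms: tetrachloromethane ClC(Cl)(Cl)Cl
Why: Appel chlorination is an SN2 displacement of the oxyphosphonium at the primary allylic carbon, so there is no allylic transposition and the Z geometry is kept.

Step 5
Reactants: 9 (2Z)-1-chlorooct-2-ene; 7 methyl (5Z,7E)-7-[(5S)-5-[(tert-butyldimethylsilyl)oxy]-2-oxocyclopent-3-en-1-ylidene]hept-5-enoate
Product: 12 methyl (5Z,7E,9S,12R,14Z)-9-[(tert-butyldimethylsilyl)oxy]-12-hydroxyprosta-5,7,10,14-tetraen-1-oate, via (2Z)-oct-2-en-1-ylbarium iodide 10 (not isolated), via barium alkoxide 11 (not isolated)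
Conditions: BaI2, Bu4NI, THF, −78 °C, divided cell, graphite-felt cathode, Pt anode, 2.2 F/mol, 9 added slowly; then 7, −78 °C; H2O
Reagents that add atoms: none
Why: Proposed new method: two-electron cathodic cleavage of the allylic C–Cl bond of 9 at −78 °C gives the (Z)-allyl carbanion directly (the allyl radical is reduced at the electrode far faster than it can rotate or dimerise), Ba2+ captures it as the ion-paired, configurationally stable allylbarium 10 with the metal on the primary carbon, and 10 adds 1,2 through its unsubstituted terminus to the non-enolisable ketone 7 from the face opposite the silyloxy group (held pseudo-axial by allylic strain with the alkylidene), forming C12–C13 and the 12R centre under control of the bought C9 centre; the closest known chemistry is the α-selective, geometry-retaining carbonyl allylation with allylbarium reagents made from chemically activated barium, together with cathodic Barbier-type allylation and low-temperature pool electrolysis.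

Step 6
Reactants: 12 methyl (5Z,7E,9S,12R,14Z)-9-[(tert-butyldimethylsilyl)oxy]-12-hydroxyprosta-5,7,10,14-tetraen-1-oate
Product: 13 methyl (5Z,7E,9S,12R,14Z)-9,12-dihydroxyprosta-5,7,10,14-tetraen-1-oate
Conditions: Bu4NF, THF, 0 °C; H2O
Reagents that add atoms: none
Why: Fluoride-mediated silyl ether cleavage (strong Si–F bond); no stereocentre is touched.

Step 7
Reactants: 13 methyl (5Z,7E,9S,12R,14Z)-9,12-dihydroxyprosta-5,7,10,14-tetraen-1-oate
Product: 14 methyl (5Z,7Z,12R,14Z)-12-hydroxy-9-oxoprosta-5,7,10,14-tetraen-1-oate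
Conditions: Dess–Martin periodinane, pyridine, CH2Cl2, 0 °C
Reagents that add atoms: none
Why: Dess–Martin oxidation of the doubly allylic secondary alcohol (the tertiary 12-OH cannot be oxidised) completes the carbonyl transposition; the alkene is unchanged but C6 now lies on the side of the new C9 carbonyl, which is 7Z, and the relay centre C9 is erased.

Step 8
Reactants: 14 methyl (5Z,7Z,12R,14Z)-12-hydroxy-9-oxoprosta-5,7,10,14-tetraen-1-oate
Product: 15 methyl (5Z,7Z,10S,11R,12S,14Z)-10,11-epoxy-12-hydroxy-9-oxoprosta-5,7,14-trien-1-oate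
Conditions: H2O2 (30% aq.), NaOH (cat.), MeOH, −30 °C
Reagents that add atoms: hydrogen peroxide OO
Why: Weitz–Scheffer nucleophilic epoxidation: hydroperoxide adds to C11 of the strained ring enone, guided by hydrogen bonding to the 12-OH and away from the octenyl chain, and the enolate closes the oxirane cis to the hydroxyl; both new centres are removed in step 9.

Step 9
Reactants: 15 methyl (5Z,7Z,10S,11R,12S,14Z)-10,11-epoxy-12-hydroxy-9-oxoprosta-5,7,14-trien-1-oate
Product: 17 methyl (5Z,7Z,12R,14Z)-10-chloro-12-hydroxy-9-oxoprosta-5,7,10,14-tetraen-1-oate (the target), via chlorohydrin 16 (not isolated)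
Conditions: HCl (4 M in dioxane), CH2Cl2, 0 °C → rt
Reagents that add atoms: hydrogen chloride Cl
Why: Acid-promoted opening of the α,β-epoxy ketone by chloride at C10 (SN2 next to the carbonyl; C11 is neopentyl-like) gives 16, whose β-hydroxy ketone dehydrates to the 2-chloro enone; C12 does not ionise because both its allylic neighbours are electron-poor.

## Compound list

1 | (4R)-4-[(tert-butyldimethylsilyl)oxy]cyclopent-2-en-1-one | O=C1C=C[C@H](O[Si](C)(C)C(C)(C)C)C1 | starting material
2 | methyl 7-hydroxyhept-5-ynoate | COC(=O)CCCC#CCO | starting material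
3 | methyl (5Z)-7-hydroxyhept-5-enoate | COC(=O)CCC/C=C\CO | intermediate
4 | methyl (5Z)-7-oxohept-5-enoate | COC(=O)CCC/C=C\C=O | intermediate
5 | lithium aldolate: methyl (5Z)-7-[5-[(tert-butyldimethylsilyl)oxy]-2-oxocyclopent-3-en-1-yl]-7-(lithiooxy)hept-5-enoate; silyloxy carbon as in 1; both epimers at the two new carbons | COC(=O)CCC/C=C\C(O[Li])C1C(=O)C=C[C@@H]1O[Si](C)(C)C(C)(C)C | intermediate
6 | aldol mesylate: methyl (5Z)-7-[5-[(tert-butyldimethylsilyl)oxy]-2-oxocyclopent-3-en-1-yl]-7-[(methanesulfonyl)oxy]hept-5-enoate; silyloxy carbon as in 1; both epimers at the two new carbons | COC(=O)CCC/C=C\C(OS(C)(=O)=O)C1C(=O)C=C[C@@H]1O[Si](C)(C)C(C)(C)C | intermediate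
7 | methyl (5Z,7E)-7-[(5S)-5-[(tert-butyldimethylsilyl)oxy]-2-oxocyclopent-3-en-1-ylidene]hept-5-enoate | COC(=O)CCC/C=C\C=C1\C(=O)C=C[C@@H]1O[Si](C)(C)C(C)(C)C | intermediate
8 | (2Z)-oct-2-en-1-ol | CCCCC/C=C\CO | starting material
9 | (2Z)-1-chlorooct-2-ene | CCCCC/C=C\CCl | intermediate
10 | (2Z)-oct-2-en-1-ylbarium iodide | CCCCC/C=C\C[Ba]I | intermediate
11 | barium alkoxide: 12-O-(iodobarium) derivative of 12 | CCCCC/C=C\C[C@@]1(O[Ba]I)C=C[C@H](O[Si](C)(C)C(C)(C)C)/C1=C\C=C/CCCC(=O)OC | intermediate
12 | methyl (5Z,7E,9S,12R,14Z)-9-[(tert-butyldimethylsilyl)oxy]-12-hydroxyprosta-5,7,10,14-tetraen-1-oate (12-OH cis to the 9-silyloxy group) | CCCCC/C=C\C[C@@]1(O)C=C[C@H](O[Si](C)(C)C(C)(C)C)/C1=C\C=C/CCCC(=O)OC | intermediate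
13 | methyl (5Z,7E,9S,12R,14Z)-9,12-dihydroxyprosta-5,7,10,14-tetraen-1-oate (cis diol) | CCCCC/C=C\C[C@@]1(O)C=C[C@H](O)/C1=C\C=C/CCCC(=O)OC | intermediate
14 | methyl (5Z,7Z,12R,14Z)-12-hydroxy-9-oxoprosta-5,7,10,14-tetraen-1-oate | CCCCC/C=C\C[C@@]1(O)C=CC(=O)/C1=C\C=C/CCCC(=O)OC | intermediate
15 | methyl (5Z,7Z,10S,11R,12S,14Z)-10,11-epoxy-12-hydroxy-9-oxoprosta-5,7,14-trien-1-oate (oxirane cis to the 12-OH) | CCCCC/C=C\C[C@@]1(O)[C@@H]2O[C@@H]2C(=O)/C1=C\C=C/CCCC(=O)OC | intermediate
16 | chlorohydrin: methyl (5Z,7Z,10R,11S,12S,14Z)-10-chloro-11,12-dihydroxy-9-oxoprosta-5,7,14-trien-1-oate (Cl anti to the 11-OH) | CCCCC/C=C\C[C@@]1(O)[C@H](O)[C@@H](Cl)C(=O)/C1=C\C=C/CCCC(=O)OC | intermediate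
17 | methyl (5Z,7Z,12R,14Z)-10-chloro-12-hydroxy-9-oxoprosta-5,7,10,14-tetraen-1-oate | CCCCC/C=C\C[C@@]1(O)C=C(Cl)C(=O)/C1=C\C=C/CCCC(=O)OC | target

## Step count and risks

Total: 9 steps. Longest linear sequence: 8 steps (steps 1, 2, 3, 5, 6, 7, 8, 9).

Most likely to fail, each with one fallback:

Step 3. Risk: a one-pot enolate aldol and elimination on a base-sensitive silyloxy enone, with a Z enal that isomerises easily and an E/Z ratio at the new alkylidene that must favour E. The fallback sets out from 2 and 1 and rejoins at 12; the alkyne is kept as a masked 5Z alkene. 2 is oxidised directly (Dess–Martin periodinane, pyridine) to methyl 7-oxohept-5-ynoate F1. Condensation with the lithium enolate of 1 under the conditions of step 3 passes through lithium aldolate F2 and aldol mesylate F3 (neither isolated) to the enynone methyl (7E)-7-[(5S)-5-[(tert-butyldimethylsilyl)oxy]-2-oxocyclopent-3-en-1-ylidene]hept-5-ynoate F4. Addition of 10 as in step 5 gives, through barium alkoxide F5, the enyne carbinol methyl (7E,9S,12R,14Z)-9-[(tert-butyldimethylsilyl)oxy]-12-hydroxyprosta-7,10,14-trien-5-yn-1-oate F6. Semi-hydrogenation of its only alkyne (H2, Pd/CaCO3 poisoned with Pb(OAc)2, quinoline) gives 12.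

Step 5 (the new step). Risk: low conductivity at −78 °C, Wurtz coupling of 10 with 9, loss of Z geometry or of α-selectivity if the catholyte warms, and conjugate addition. The fallback uses known chemistry, sets out from 7 and rejoins at 12. Oct-2-yne is lithiated at its methyl group (n-BuLi, TMEDA, THF) and transmetalated with ClTi(OiPr)3 to triisopropoxy(octa-1,2-dien-3-yl)titanium F7. Allenyltitanium reagents of this kind add to ketones through the CH2 terminus, so 7 gives at −78 °C, through titanium alkoxide F8, the homopropargylic alcohol methyl (5Z,7E,9S,12R)-9-[(tert-butyldimethylsilyl)oxy]-12-hydroxyprosta-5,7,10-trien-14-yn-1-oate F9, again by attack anti to the silyloxy group. Semi-hydrogenation over Pd/CaCO3 poisoned with Pb(OAc)2 with quinoline turns the 14-yne into the 14Z alkene, which is 12.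

Step 8. Risk: the ring enone must be epoxidised chemoselectively next to a Z,Z-dienone, and reversible hydroperoxide addition at C7 could erode the 7Z geometry. The fallback sets out from 14 and rejoins at 17. It is a direct α-chlorination with PhICl2 and pyridine (CH2Cl2, 0 °C), the known nucleophile-assisted α-halogenation of enones: pyridine adds to C11, the enolate is chlorinated at C10, and pyridine is expelled. It bypasses 15 and 16 and makes no new compound.

## Further compounds

F1 | step 3 | methyl 7-oxohept-5-ynoate | COC(=O)CCCC#CC=O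
F2 | step 3 | lithium aldolate: methyl 7-[5-[(tert-butyldimethylsilyl)oxy]-2-oxocyclopent-3-en-1-yl]-7-(lithiooxy)hept-5-ynoate; silyloxy carbon as in 1; both epimers at the two new carbons | COC(=O)CCCC#CC(O[Li])C1C(=O)C=C[C@@H]1O[Si](C)(C)C(C)(C)C
F3 | step 3 | aldol mesylate: methyl 7-[5-[(tert-butyldimethylsilyl)oxy]-2-oxocyclopent-3-en-1-yl]-7-[(methanesulfonyl)oxy]hept-5-ynoate; silyloxy carbon as in 1; both epimers at the two new carbons | COC(=O)CCCC#CC(OS(C)(=O)=O)C1C(=O)C=C[C@@H]1O[Si](C)(C)C(C)(C)C
F4 | step 3 | methyl (7E)-7-[(5S)-5-[(tert-butyldimethylsilyl)oxy]-2-oxocyclopent-3-en-1-ylidene]hept-5-ynoate | COC(=O)CCCC#C/C=C1/C(=O)C=C[C@@H]1O[Si](C)(C)C(C)(C)C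
F5 | step 3 | barium alkoxide: 12-O-(iodobarium) derivative of F6 | CCCCC/C=C\C[C@@]1(O[Ba]I)C=C[C@H](O[Si](C)(C)C(C)(C)C)/C1=C\C#CCCCC(=O)OC
F6 | step 3 | methyl (7E,9S,12R,14Z)-9-[(tert-butyldimethylsilyl)oxy]-12-hydroxyprosta-7,10,14-trien-5-yn-1-oate | CCCCC/C=C\C[C@@]1(O)C=C[C@H](O[Si](C)(C)C(C)(C)C)/C1=C\C#CCCCC(=O)OC
F7 | step 5 | triisopropoxy(octa-1,2-dien-3-yl)titanium | C=C=C(CCCCC)[Ti](OC(C)C)(OC(C)C)OC(C)C
F8 | step 5 | titanium alkoxide: 12-O-(triisopropoxytitanium) derivative of F9 | CCCCCC#CC[C@@]1(O[Ti](OC(C)C)(OC(C)C)OC(C)C)C=C[C@H](O[Si](C)(C)C(C)(C)C)/C1=C\C=C/CCCC(=O)OC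
F9 | step 5 | methyl (5Z,7E,9S,12R)-9-[(tert-butyldimethylsilyl)oxy]-12-hydroxyprosta-5,7,10-trien-14-yn-1-oate | CCCCCC#CC[C@@]1(O)C=C[C@H](O[Si](C)(C)C(C)(C)C)/C1=C\C=C/CCCC(=O)OC
F0 | step 8 | none | none
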